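**Strategy.** Ring B, the hexasubstituted resorcinol ring, is built rather than substituted. Its C3(OH)–C4(H)–C5(OH)–C6(prenyl) edge is a γ-prenylated acetoacetate unit, and its adjacent C1 and C2, which carry the aroyl and formyl carbons, form a 1,4-dicarbonyl array that maps onto an alkyne flanked by an aryl carbinol and an ester. A Diels–Alder reaction of the derived 1-methoxy-1,3-bis(silyloxy)diene with methyl 4-aryl-4-silyloxybut-2-ynoate, whose aryl group is the finished bromo-orcinol ring A, therefore forges ring B, aromatises it and closes a 3-arylphthalide in one operation. Lactone reduction, double oxidation and MOM removal then release the keto-aldehyde.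

Key step: step 10

Remark: ring A is the brominated ring; ring B is numbered C1 (aroyl), C2 (formyl), C3 (OH), C4 (H), C5 (OH), C6 (prenyl). Carbon-metalated species and cascade intermediates are numbered, whereas oxygen-bound salts or borates that exist only until work-up are regarded as the salt form of the compound shown. All carbinol-containing intermediates are racemic.

Step 1
Reactants: 1 3,5-dimethoxytoluene
Product: 3 2,6-dimethoxy-4-methylbenzaldehyde, via aryllithium 2 (not isolated)
Conditions: n-BuLi, TMEDA, Et2O, 0 °C to rt; DMF, 0 °C to rt; 1 M aq HCl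
Reagents that add atoms: N,N-dimethylformamide CN(C)C=O (formyl group of 3); n-butyllithium [Li]CCCC (lithium of 2 only)
Why: Directed ortho-metalation occurs at the ring carbon flanked by both methoxy groups, the most acidic and doubly coordinated site, and formylation of the aryllithium with DMF then gives the symmetric aldehyde.

Step 2
Reactants: 3 2,6-dimethoxy-4-methylbenzaldehyde
Product: 4 3-bromo-2,6-dimethoxy-4-methylbenzaldehyde
Conditions: NBS (1.05 equiv), MeCN, 0 °C to rt, dark
Reagents that add atoms: N-bromosuccinimide O=C1CCC(=O)N1Br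
Why: Electrophilic aromatic bromination can only take place at the two equivalent ring CH positions (each ortho to one methoxy group and para to the other), so a single monobromide should form, and the first bromine slows a second substitution.

Step 3
Reactants: 4 3-bromo-2,6-dimethoxy-4-methylbenzaldehyde
Product: 5 3-bromo-2-hydroxy-6-methoxy-4-methylbenzaldehyde
Conditions: BCl3 (1.1 equiv), CH2Cl2, −78 to 0 °C; H2O
Reagents that add atoms: none
Why: In this chelation-assisted Lewis acid ether cleavage ortho to a carbonyl, the methoxy group wedged between CHO and Br is twisted out of the ring plane, which makes its oxygen the more basic and its cleavage strain-relieving, so it is expected to be cleaved in preference to the unhindered one, and the boron chelate formed should stop a second demethylation.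

Step 4
Reactants: 5 3-bromo-2-hydroxy-6-methoxy-4-methylbenzaldehyde
Product: 6 3-bromo-6-methoxy-2-(methoxymethoxy)-4-methylbenzaldehyde
Conditions: NaH, DMF, 0 °C; MOMCl, 0 °C to rt
Reagents that add atoms: chloromethyl methyl ether COCCl
Why: Williamson-type O-alkylation of the sodium phenoxide with the very reactive chloromethyl ether masks the chelated phenol as an acetal that tolerates the later acetylide, fluoride, hydride and Swern conditions.

Step 5
Reactants: 6 3-bromo-6-methoxy-2-(methoxymethoxy)-4-methylbenzaldehyde; 7 methyl propiolate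
Product: 9 methyl 4-[3-bromo-6-methoxy-2-(methoxymethoxy)-4-methylphenyl]-4-hydroxybut-2-ynoate (racemic), via lithium acetylide 8 (not isolated)
Conditions: 7, LiN(SiMe3)2, THF, −78 °C; then 6, −78 °C; AcOH, −78 °C
Reagents that add atoms: lithium bis(trimethylsilyl)amide [Li]N([Si](C)(C)C)[Si](C)(C)C (lithium of 8 only)
Why: This is a 1,2-addition of a lithium acetylide to an aldehyde in which the small linear nucleophile can reach the di-ortho-substituted carbonyl; the new carbinol centre is formed without control (racemic), which is immaterial because it later becomes the ketone carbon, and the cold acidic quench prevents base-induced isomerisation of the hydroxy ynoate.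

Step 6
Reactants: 9 hydroxy ynoate
Product: 10 methyl 4-[3-bromo-6-methoxy-2-(methoxymethoxy)-4-methylphenyl]-4-(triethylsilyloxy)but-2-ynoate (racemic)
Conditions: TESCl, imidazole, CH2Cl2, 0 °C
Reagents that add atoms: chlorotriethylsilane CC[Si](CC)(CC)Cl
Why: Imidazole-promoted silylation of the secondary alcohol removes the acidic hydroxyl that would consume the silyl ketene acetal diene, and the triethylsilyl ether should survive heating yet be cleaved by fluoride in the key step.

Step 7
Reactants: 11 methyl acetoacetate; 12 prenyl bromide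
Product: 14 methyl 7-methyl-3-oxooct-6-enoate, via acetoacetate dianion 13 (not isolated)
Conditions: NaH, THF, 0 °C; n-BuLi, 0 °C; 12, 0 °C to rt; 1 M aq HCl
Reagents that add atoms: sodium hydride [Na+].[H-] (sodium of 13 only); n-butyllithium [Li]CCCC (lithium of 13 only)
Why: In this acetoacetate dianion alkylation the more basic terminal (gamma) carbanion attacks the primary allylic bromide in an SN2 reaction, leaving the stabilised alpha position untouched.

Step 8
Reactants: 14 methyl 7-methyl-3-oxooct-6-enoate
Product: 15 methyl 7-methyl-3-(trimethylsilyloxy)octa-2,6-dienoate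
Conditions: TMSCl, Et3N, hexane, rt; filter, concentrate
Reagents that add atoms: chlorotrimethylsilane C[Si](C)(C)Cl
Why: O-Silylation of the readily enolised beta-keto ester with TMSCl and Et3N gives the silyl enol ether, whose alkene geometry does not matter because this bond becomes the central single bond of the diene.

Step 9
Reactants: 15 silyl enol ether
Product: 17 (3Z)-1-methoxy-7-methyl-1,3-bis(trimethylsilyloxy)octa-1,3,6-triene, via lithium dienolate 16 (not isolated)
Conditions: LiN(i-Pr)2 (commercial solution), THF, −78 °C; TMSCl, −78 °C to rt; hexane, filter under Ar; use at once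
Reagents that add atoms: chlorotrimethylsilane C[Si](C)(C)Cl; lithium diisopropylamide [Li]N(C(C)C)C(C)C (lithium of 16 only)
Why: Kinetic gamma-deprotonation of the beta-silyloxy enoate gives the extended ester enolate, and its O-silylation yields the 1-methoxy-1,3-bis(silyloxy)diene with the 3Z geometry usual for this procedure, which places the prenyl group on the outer side of the s-cis diene.

Step 10
Reactants: 10 TES-protected ynoate; 17 bis(silyloxy)diene
Product: 20 3-[3-bromo-6-methoxy-2-(methoxymethoxy)-4-methylphenyl]-5,7-dihydroxy-4-(3-methylbut-2-enyl)-3H-isobenzofuran-1-one (racemic), via cycloadduct 18 (not isolated), via seco hydroxy ester 19 (not isolated)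
Conditions: 17 (3 equiv, two portions), PhMe (2 M), 110 °C, sealed tube; then Bu4NF, THF, 0 °C to rt; 0.5 M aq HCl
Reagents that add atoms: none
Why: The electron-rich diene adds to the ynoate in an asynchronous [4+2] cycloaddition in which its prenyl-bearing C4 terminus bonds to the alkyne carbon beta to the ester (the one carrying the silyloxy-aryl-methyl group) and its ketene acetal carbon C1 bonds to the ester-bearing alpha carbon, closing the six-membered carbocycle as cyclohexa-1,4-diene 18. Fluoride then removes the silyl groups, the ring hemiketal expels methanol and the dienone tautomerises to resorcinol 19, whose freed benzylic alkoxide attacks the neighbouring ester in a 5-exo-trig acyl substitution that closes the lactone. The closest known reaction type is the Diels–Alder benzannulation of 1-alkoxy-1,3-bis(silyloxy)-1,3-dienes with alkynoates to 2,4-dihydroxybenzoates and with 4-oxygenated but-2-ynoates to phthalides. The sp3 ring carbons of 18 are erased on aromatisation and the carbinol carbon remains racemic, so no stereocontrol is required. The only selectivity needed is regioselectivity, which is secured because the ester is the sole acceptor on the alkyne (the second carbonyl is held back as a silyl-protected carbinol) and C4 is the nucleophilic end of the diene. The excess of the thermally labile diene compensates for the slow addition to the beta-branched alkyne, and the fluoride work-up avoids acid that could ionise the electron-rich benzylic carbinol next to the prenyl group or remove the MOM group.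

Step 11
Reactants: 20 dihydroxy phthalide
Product: 21 3-[3-bromo-6-methoxy-2-(methoxymethoxy)-4-methylphenyl]-5,7-bis(methoxymethoxy)-4-(3-methylbut-2-enyl)-3H-isobenzofuran-1-one (racemic)
Conditions: MOMCl, i-Pr2NEt, Bu4NI (cat.), CH2Cl2, 0 to 40 °C
Reagents that add atoms: chloromethyl methyl ether COCCl
Why: O-Alkylation of both ring B phenols (the chelated one beside the lactone carbonyl being the reason for iodide catalysis and warming) removes the acidic, oxidisable phenols before hydride reduction and Swern oxidation.

Step 12
Reactants: 21 tris-MOM phthalide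
Product: 22 [3-bromo-6-methoxy-2-(methoxymethoxy)-4-methylphenyl][2-(hydroxymethyl)-3,5-bis(methoxymethoxy)-6-(3-methylbut-2-enyl)phenyl]methanol (racemic)
Conditions: LiAlH4, THF, 0 °C; Na2SO4·10H2O
Reagents that add atoms: none
Why: Hydride reduction of a lactone to the diol is fast at 0 °C, whereas the aryl bromide, the MOM acetals and the trisubstituted alkene should be inert to LiAlH4 under these conditions, and the neutral work-up protects the acid-sensitive diaryl carbinol.

Step 13
Reactants: 22 tris-MOM diol
Product: 24 2-[3-bromo-6-methoxy-2-(methoxymethoxy)-4-methylbenzoyl]-4,6-bis(methoxymethoxy)-3-(3-methylbut-2-enyl)benzaldehyde, via bis(alkoxysulfonium) salt 23 (not isolated)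
Conditions: (COCl)2 (5 equiv), DMSO (10 equiv), CH2Cl2, −78 °C; 22, −78 °C, 45 min; Et3N (15 equiv), −78 to 0 °C
Reagents that add atoms: dimethyl sulfoxide CS(C)=O (dimethylsulfonium groups of 23 only); oxalyl chloride O=C(Cl)C(=O)Cl (chloride counter-ions of 23 only)
Why: In this double Swern oxidation the excess chlorodimethylsulfonium chloride converts both hydroxyls into alkoxysulfonium ions before any base is present, so aldehyde and ketone appear together when Et3N is added and no free hydroxyl is left to form a lactol that could be re-oxidised to the phthalide.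

Step 14
Reactants: 24 tris-MOM pestalone B
Product: 25 pestalone B
Conditions: 3 M aq HCl, THF, 40 °C
Reagents that add atoms: none
Why: Acid-catalysed acetal hydrolysis should remove all three MOM groups (those ortho to a carbonyl fastest), while the absence of base and amines avoids isomerisation of the ortho-formyl benzophenone to a phthalide and the moderate acidity should spare the prenyl group from cyclising onto the adjacent phenol.

**Compound list**

1 | 3,5-dimethoxytoluene | COc1cc(C)cc(OC)c1 | starting material
2 | (2,6-dimethoxy-4-methylphenyl)lithium, formed in the flask | [Li]c1c(OC)cc(C)cc1OC | intermediate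
3 | 2,6-dimethoxy-4-methylbenzaldehyde | COc1cc(C)cc(OC)c1C=O | intermediate
4 | 3-bromo-2,6-dimethoxy-4-methylbenzaldehyde | COc1cc(C)c(Br)c(OC)c1C=O | intermediate
5 | 3-bromo-2-hydroxy-6-methoxy-4-methylbenzaldehyde | COc1cc(C)c(Br)c(O)c1C=O | intermediate
6 | 3-bromo-6-methoxy-2-(methoxymethoxy)-4-methylbenzaldehyde | COCOc1c(Br)c(C)cc(OC)c1C=O | intermediate
7 | methyl propiolate (methyl prop-2-ynoate) | C#CC(=O)OC | starting material
8 | methyl 3-lithioprop-2-ynoate, formed in the flask | [Li]C#CC(=O)OC | intermediate
9 | methyl 4-[3-bromo-6-methoxy-2-(methoxymethoxy)-4-methylphenyl]-4-hydroxybut-2-ynoate (racemic) | COC(=O)C#CC(O)c1c(OCOC)c(Br)c(C)cc1OC | intermediate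
10 | methyl 4-[3-bromo-6-methoxy-2-(methoxymethoxy)-4-methylphenyl]-4-(triethylsilyloxy)but-2-ynoate (racemic) | COC(=O)C#CC(O[Si](CC)(CC)CC)c1c(OCOC)c(Br)c(C)cc1OC | intermediate
11 | methyl acetoacetate | COC(=O)CC(C)=O | starting material
12 | prenyl bromide (1-bromo-3-methylbut-2-ene) | CC(C)=CCBr | starting material
13 | sodium lithium dianion of methyl acetoacetate (dienolate form), formed in the flask | COC([O-])=CC([O-])=C.[Na+].[Li+] | intermediate
14 | methyl 7-methyl-3-oxooct-6-enoate | COC(=O)CC(=O)CCC=C(C)C | intermediate
15 | methyl 7-methyl-3-(trimethylsilyloxy)octa-2,6-dienoate (2E/2Z mixture, geometry of no consequence) | COC(=O)C=C(O[Si](C)(C)C)CCC=C(C)C | intermediate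
16 | lithium (3Z)-1-methoxy-7-methyl-3-(trimethylsilyloxy)octa-1,3,6-trien-1-olate, formed in the flask | [Li+].COC([O-])=C/C(O[Si](C)(C)C)=C/CC=C(C)C | intermediate
17 | (3Z)-1-methoxy-7-methyl-1,3-bis(trimethylsilyloxy)octa-1,3,6-triene (C1=C2 geometry undefined and of no consequence) | COC(O[Si](C)(C)C)=C/C(O[Si](C)(C)C)=C/CC=C(C)C | intermediate
18 | methyl 2-{[3-bromo-6-methoxy-2-(methoxymethoxy)-4-methylphenyl](triethylsilyloxy)methyl}-6-methoxy-3-(3-methylbut-2-enyl)-4,6-bis(trimethylsilyloxy)cyclohexa-1,4-diene-1-carboxylate (diastereomer mixture), formed in the flask | COC(=O)C1=C(C(O[Si](CC)(CC)CC)c2c(OCOC)c(Br)c(C)cc2OC)C(CC=C(C)C)C(O[Si](C)(C)C)=CC1(OC)O[Si](C)(C)C | intermediate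
19 | methyl 2-{[3-bromo-6-methoxy-2-(methoxymethoxy)-4-methylphenyl](hydroxy)methyl}-4,6-dihydroxy-3-(3-methylbut-2-enyl)benzoate (racemic), formed in the flask | COC(=O)c1c(O)cc(O)c(CC=C(C)C)c1C(O)c1c(OCOC)c(Br)c(C)cc1OC | intermediate
20 | 3-[3-bromo-6-methoxy-2-(methoxymethoxy)-4-methylphenyl]-5,7-dihydroxy-4-(3-methylbut-2-enyl)-3H-isobenzofuran-1-one (racemic) | O=C1OC(c2c(OCOC)c(Br)c(C)cc2OC)c2c1c(O)cc(O)c2CC=C(C)C | intermediate
21 | 3-[3-bromo-6-methoxy-2-(methoxymethoxy)-4-methylphenyl]-5,7-bis(methoxymethoxy)-4-(3-methylbut-2-enyl)-3H-isobenzofuran-1-one (racemic) | O=C1OC(c2c(OCOC)c(Br)c(C)cc2OC)c2c1c(OCOC)cc(OCOC)c2CC=C(C)C | intermediate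
22 | [3-bromo-6-methoxy-2-(methoxymethoxy)-4-methylphenyl][2-(hydroxymethyl)-3,5-bis(methoxymethoxy)-6-(3-methylbut-2-enyl)phenyl]methanol (racemic) | OCc1c(OCOC)cc(OCOC)c(CC=C(C)C)c1C(O)c1c(OCOC)c(Br)c(C)cc1OC | intermediate
23 | bis(dimethylsulfonium) derivative of 22 on both carbinol oxygens, dichloride, formed in the flask | C[S+](C)OCc1c(OCOC)cc(OCOC)c(CC=C(C)C)c1C(O[S+](C)C)c1c(OCOC)c(Br)c(C)cc1OC.[Cl-].[Cl-] | intermediate
24 | 2-[3-bromo-6-methoxy-2-(methoxymethoxy)-4-methylbenzoyl]-4,6-bis(methoxymethoxy)-3-(3-methylbut-2-enyl)benzaldehyde | O=Cc1c(OCOC)cc(OCOC)c(CC=C(C)C)c1C(=O)c1c(OCOC)c(Br)c(C)cc1OC | intermediate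
25 | pestalone B, 2-(3-bromo-2-hydroxy-6-methoxy-4-methylbenzoyl)-4,6-dihydroxy-3-(3-methylbut-2-enyl)benzaldehyde | COc1cc(C)c(Br)c(O)c1C(=O)c1c(C=O)c(O)cc(O)c1CC=C(C)C | target

**Step count.** Total: 14 steps. Longest linear sequence: 11 steps (steps 1–6 and 10–14, from 3,5-dimethoxytoluene); the diene branch is 3 steps (steps 7–9).

**Steps most likely to fail**

Step 10. The cycloaddition to the hindered, singly activated alkyne may be slower than thermal silyl migration and decomposition of diene 17, so that the diene is consumed without ring formation. The fallback sets out from 10 and comes back at 22, and raises dienophile reactivity by changing the oxidation level of the acceptor. Ynoate 10 would be reduced with i-Bu2AlH (CH2Cl2, −78 °C) to the propargylic alcohol 4-aryl-4-(triethylsilyloxy)but-2-yn-1-ol F1 and oxidised with MnO2 to 4-aryl-4-(triethylsilyloxy)but-2-ynal F2. Ynals are much stronger dienophiles than ynoates, so the addition of 17 should proceed at or near room temperature with the same regiochemistry (the formyl group is again the only acceptor) to give the cyclohexadiene carbaldehyde cycloadduct F3. K2CO3 in MeOH would cleave the aryl silyl ethers and expel methanol while keeping the TES ether, giving the TES-protected dihydroxy benzaldehyde F4. MOMCl with i-Pr2NEt would give the bis-MOM aldehyde F5, NaBH4 in MeOH the TES-protected benzylic alcohol F6, and Bu4NF would remove the TES group to deliver diol 22, bypassing the phthalide.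

Step 13. Incomplete activation of the crowded diaryl carbinol, or its ionisation once activated, would let the aldehyde appear beside a free hydroxyl, followed by lactol closure and re-oxidation towards phthalide 21. The fallback sets out from 22 and comes back at 24, oxidising the two carbinols one at a time in the order that cannot lead to a lactone. Selective silylation of the primary hydroxyl (TBSCl, imidazole) would give the mono-TBS ether F7. Dess–Martin periodinane would oxidise the remaining secondary carbinol to the TBS-protected benzophenone F8. HF·pyridine would free the primary alcohol to give the keto alcohol F9. A final Dess–Martin oxidation would give 24, because any hemiketal formed from the ketone is tertiary and cannot be over-oxidised.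

Step 3. BCl3 may attack the unhindered methoxy group or both ethers, giving the regioisomeric phenol or the diphenol; the assignment of 5 would be checked by an NOE between the ring hydrogen and the surviving OCH3. The fallback sets out from 3 and comes back at 5, differentiating the two oxygens before the bromine is introduced. Mono-demethylation of symmetric 3 with BCl3 (no regiochemical question) would give 2-hydroxy-6-methoxy-4-methylbenzaldehyde F10. Acetylation (Ac2O, pyridine) would give 2-formyl-3-methoxy-5-methylphenyl acetate F11. In F11 the methoxy group is by far the stronger donor, so NBS bromination should go para to it and ortho to the acetoxy group, giving 6-bromo-2-formyl-3-methoxy-5-methylphenyl acetate F12. K2CO3 in MeOH would then remove the acetate to give 5.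

**Further compounds**

F1 | step 10 | 4-[3-bromo-6-methoxy-2-(methoxymethoxy)-4-methylphenyl]-4-(triethylsilyloxy)but-2-yn-1-ol (racemic) | OCC#CC(O[Si](CC)(CC)CC)c1c(OCOC)c(Br)c(C)cc1OC
F2 | step 10 | 4-[3-bromo-6-methoxy-2-(methoxymethoxy)-4-methylphenyl]-4-(triethylsilyloxy)but-2-ynal (racemic) | O=CC#CC(O[Si](CC)(CC)CC)c1c(OCOC)c(Br)c(C)cc1OC
F3 | step 10 | 2-{[3-bromo-6-methoxy-2-(methoxymethoxy)-4-methylphenyl](triethylsilyloxy)methyl}-6-methoxy-3-(3-methylbut-2-enyl)-4,6-bis(trimethylsilyloxy)cyclohexa-1,4-diene-1-carbaldehyde (diastereomer mixture) | O=CC1=C(C(O[Si](CC)(CC)CC)c2c(OCOC)c(Br)c(C)cc2OC)C(CC=C(C)C)C(O[Si](C)(C)C)=CC1(OC)O[Si](C)(C)C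
F4 | step 10 | 2-{[3-bromo-6-methoxy-2-(methoxymethoxy)-4-methylphenyl](triethylsilyloxy)methyl}-4,6-dihydroxy-3-(3-methylbut-2-enyl)benzaldehyde (racemic) | O=Cc1c(O)cc(O)c(CC=C(C)C)c1C(O[Si](CC)(CC)CC)c1c(OCOC)c(Br)c(C)cc1OC
F5 | step 10 | 2-{[3-bromo-6-methoxy-2-(methoxymethoxy)-4-methylphenyl](triethylsilyloxy)methyl}-4,6-bis(methoxymethoxy)-3-(3-methylbut-2-enyl)benzaldehyde (racemic) | O=Cc1c(OCOC)cc(OCOC)c(CC=C(C)C)c1C(O[Si](CC)(CC)CC)c1c(OCOC)c(Br)c(C)cc1OC
F6 | step 10 | [2-{[3-bromo-6-methoxy-2-(methoxymethoxy)-4-methylphenyl](triethylsilyloxy)methyl}-4,6-bis(methoxymethoxy)-3-(3-methylbut-2-enyl)phenyl]methanol (racemic) | OCc1c(OCOC)cc(OCOC)c(CC=C(C)C)c1C(O[Si](CC)(CC)CC)c1c(OCOC)c(Br)c(C)cc1OC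
F7 | step 13 | [3-bromo-6-methoxy-2-(methoxymethoxy)-4-methylphenyl][2-(tert-butyldimethylsilyloxymethyl)-3,5-bis(methoxymethoxy)-6-(3-methylbut-2-enyl)phenyl]methanol (racemic) | CC(C)(C)[Si](C)(C)OCc1c(OCOC)cc(OCOC)c(CC=C(C)C)c1C(O)c1c(OCOC)c(Br)c(C)cc1OC
F8 | step 13 | [3-bromo-6-methoxy-2-(methoxymethoxy)-4-methylphenyl][2-(tert-butyldimethylsilyloxymethyl)-3,5-bis(methoxymethoxy)-6-(3-methylbut-2-enyl)phenyl]methanone | CC(C)(C)[Si](C)(C)OCc1c(OCOC)cc(OCOC)c(CC=C(C)C)c1C(=O)c1c(OCOC)c(Br)c(C)cc1OC
F9 | step 13 | [3-bromo-6-methoxy-2-(methoxymethoxy)-4-methylphenyl][2-(hydroxymethyl)-3,5-bis(methoxymethoxy)-6-(3-methylbut-2-enyl)phenyl]methanone | OCc1c(OCOC)cc(OCOC)c(CC=C(C)C)c1C(=O)c1c(OCOC)c(Br)c(C)cc1OC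
F10 | step 3 | 2-hydroxy-6-methoxy-4-methylbenzaldehyde | COc1cc(C)cc(O)c1C=O
F11 | step 3 | 2-formyl-3-methoxy-5-methylphenyl acetate | COc1cc(C)cc(OC(C)=O)c1C=O
F12 | step 3 | 6-bromo-2-formyl-3-methoxy-5-methylphenyl acetate | COc1cc(C)c(Br)c(OC(C)=O)c1C=O
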